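**Retrosynthetic overview**
1. Target 27 ⇐ equatorial C–Br by SN2 inversion of axial alcohol 25; homoprenyl arm ⇐ 3-hydroxypropyl arm (oxidation, Wittig); tertiary ring carbinol ⇐ equatorial methyl addition to ring ketone 19; 19 ⇐ oxidative decarboxylation of acid 17.
2. Key disconnection (cyclohexane, two bonds): CH2–C(Me)OH and CH(side chain)–C(quaternary), i.e. a [4+2] of the cyclic 2-alkoxydiene 4 with the (E)-enoyl imide 13. (S)-Linalool supplies the side-chain carbinol centre; the oxazolidinone sets the absolute configuration of the ring.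
3. Enabling feature: the ring run C(quaternary)–CHBr–CH2–CH2 carries its heteroatom on the second carbon, 1,4 to the carbinol carbon. At the enol ether oxidation level this run is a 2-oxy-1,3-diene, and the first three carbons of the homoprenyl arm can be tied to that oxygen as a temporary dihydropyran ring. The ring fixes the enol ether geometry (hence the quaternary centre) and masks both the ketone and the arm.
4. The two remaining ring atoms (carbinol carbon and side-chain CH) are the α- and β-carbons of the dienophile; its directing acyl group is afterwards excised to the ketone.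
5. Ring order: temporary dihydropyran (steps 1–3), then the cyclohexane (step 8), then opening of the dihydropyran (step 13).

Key step: step 8

Assumption: (S)-(+)-linalool of high enantiomeric purity is taken as the commercial source of the side-chain centre; the ketal carbon formed in step 8 is drawn as the expected trans-fused anomer and is destroyed again in step 13.

Step 1
Reactants: 1 δ-valerolactone (oxan-2-one)
Product: 2 3-methyloxan-2-one (racemic)
Conditions: LiN(i-Pr)2, THF, −78 °C; MeI, −78 to −20 °C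
Reagents that add atoms: iodomethane, CI
Why: Enolate alkylation of the lactone lithium enolate; the new stereocentre is of no consequence because it becomes sp2 in step 2.

Step 2
Reactants: 2 3-methyloxan-2-one
Product: 3 5-methyl-3,4-dihydro-2H-pyran-6-yl diphenyl phosphate
Conditions: KN(SiMe3)2, (PhO)2P(O)Cl, THF/HMPA, −78 °C
Reagents that add atoms: diphenyl chlorophosphate, O=P(Cl)(Oc1ccccc1)Oc1ccccc1
Why: O-Phosphorylation of the potassium lactone enolate (ketene acetal phosphate formation) gives a cross-coupling electrophile in which ring oxygen and ring CH2 are necessarily cis across the enol ether double bond.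

Step 3
Reactants: 3 5-methyl-3,4-dihydro-2H-pyran-6-yl diphenyl phosphate
Product: 4 6-ethenyl-5-methyl-3,4-dihydro-2H-pyran
Conditions: CH2=CHSnBu3, Pd(PPh3)4 (5 mol %), LiCl, THF, reflux
Reagents that add atoms: tributyl(vinyl)stannane, C=C[Sn](CCCC)(CCCC)CCCC
Why: Stille cross-coupling of a lactone-derived ketene acetal phosphate with a vinylstannane, a standard entry to cyclic 2-alkoxy-1,3-dienes, should keep the ring-fixed alkene geometry.

Step 4
Reactants: 5 (S)-(+)-linalool
Product: 6 (3S)-3,7-dimethyl-3-(triethylsilyloxy)octa-1,6-diene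
Conditions: Et3SiOTf, 2,6-lutidine, CH2Cl2, −78 to 0 °C
Reagents that add atoms: triethylsilyl trifluoromethanesulfonate, CC[Si](CC)(CC)OS(=O)(=O)C(F)(F)F
Why: Silyl ether formation at the tertiary allylic alcohol with a silyl triflate; the carbinol centre is not touched.

Step 5
Reactants: 6 (3S)-3,7-dimethyl-3-(triethylsilyloxy)octa-1,6-diene
Product: 8 (4S)-4-methyl-4-(triethylsilyloxy)hex-5-enal, via secondary ozonide 7 (not isolated)
Conditions: O3 (1.0 equiv, metered), CH2Cl2, −78 °C; PPh3, −78 °C to rt
Reagents that add atoms: ozone, [O-][O+]=O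
Why: Chemoselective ozonolysis with reductive work-up; the electron-rich trisubstituted alkene should react far faster than the vinyl group next to the quaternary silyloxy carbon.

Step 6
Reactants: 8 (4S)-4-methyl-4-(triethylsilyloxy)hex-5-enal
Product: 10 (2E,6S)-6-methyl-6-(triethylsilyloxy)octa-2,7-dienoic acid, via alkylidenemalonic acid 9 (not isolated)
Conditions: CH2(CO2H)2, pyridine, piperidine (cat.), rt then 60 °C
Reagents that add atoms: malonic acid, OC(=O)CC(=O)O
Why: Knoevenagel–Doebner condensation; decarboxylation of the alkylidenemalonic acid should give the (E)-2-enoic acid.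

Step 7
Reactants: 10 (2E,6S)-6-methyl-6-(triethylsilyloxy)octa-2,7-dienoic acid; 11 (4S)-4-benzyl-1,3-oxazolidin-2-one
Product: 13 (4S)-4-benzyl-3-[(2E,6S)-6-methyl-6-(triethylsilyloxy)octa-2,7-dienoyl]-1,3-oxazolidin-2-one, via mixed pivalic anhydride 12 (not isolated)
Conditions: t-BuCOCl, Et3N, THF, −20 °C; then 11, LiCl, rt
Reagents that add atoms: pivaloyl chloride, CC(C)(C)C(Cl)=O (its acyl group is carried by intermediate 12 only)
Why: N-Acylation of the oxazolidinone by a mixed anhydride (acyl transfer at the less hindered carbonyl), the standard preparation of enoyl imides, leaves the E-alkene and both stereocentres unchanged.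

Step 8
Reactants: 13 (4S)-4-benzyl-3-[(2E,6S)-6-methyl-6-(triethylsilyloxy)octa-2,7-dienoyl]-1,3-oxazolidin-2-one; 4 6-ethenyl-5-methyl-3,4-dihydro-2H-pyran
Product: 15 (4S)-4-benzyl-3-{[(4aS,5R,6S,8aS)-8a-methoxy-4a-methyl-5-[(3S)-3-methyl-3-(triethylsilyloxy)pent-4-en-1-yl]octahydro-2H-chromen-6-yl]carbonyl}-1,3-oxazolidin-2-one, via enol ether cycloadduct 14 (not isolated)
Conditions: 4 (3 equiv), Et2AlCl (1.6 equiv), CH2Cl2, −78 to −40 °C; aq. KNaC4H4O6 work-up; crude product in MeOH, PPTS (cat.), 0 °C
Reagents that add atoms: methanol, CO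
Why: Lewis-acid-promoted, normal-electron-demand Diels–Alder reaction of an N-enoyl oxazolidinone: Et2AlCl converts imide 13 into a cationic bidentate aluminium chelate with an s-cis enoyl group, whose β-carbon is attacked by the fully substituted enol ether carbon of diene 4 while the vinyl terminus bonds to the α-carbon, in a concerted but strongly asynchronous [4+2] (in the stepwise limit a Mukaiyama–Michael addition followed by 6-(enolexo)-endo-trig collapse of the aluminium enolate onto the alkoxyallyl cation). The closest known reaction types are the auxiliary-controlled Diels–Alder reactions of crotonoyl oxazolidinones with acyclic dienes under Et2AlCl and the Lewis-acid Diels–Alder reactions of hindered 2-oxygenated dienes that create quaternary carbons. The cyclohexene is the only ring closed, by [4+2] cycloaddition, as the "para" regioisomer because the ring oxygen makes the methyl-bearing diene terminus the nucleophilic one and the imide β-carbon is the electrophilic one. The side-chain CH is set by the benzyl group of the (S)-auxiliary, which shields one face of the chelated dienophile, the acyl-bearing CH by the E-alkene (suprafacial addition, acyl trans to the side chain), and the quaternary carbon by the endo transition state combined with the diene geometry that the dihydropyran ring fixes (ring CH2 outside, methyl inside), so that the C-methyl group should end cis to the side chain. The step therefore needs regio-, endo- and π-facial selectivity, secured by the enol ether polarisation, the chelated acyl group and the auxiliary, while the achiral diene needs no facial control of its own. Acidic methanol then adds across the labile enol ether (oxocarbenium capture anti to the angular methyl group) to give the stable mixed ketal that masks the future C–Br carbon.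

Step 9
Reactants: 15 ketal imide
Product: 17 (4aS,5R,6S,8aS)-8a-methoxy-4a-methyl-5-[(3S)-3-methyl-3-(triethylsilyloxy)pent-4-en-1-yl]octahydro-2H-chromene-6-carboxylic acid, via peroxy acid 16 (not isolated)
Conditions: LiOH, H2O2, THF/H2O, 0 °C; Na2SO3; cold dilute HCl to pH 5, acid used at once
Reagents that add atoms: hydrogen peroxide (as LiOOH), OO
Why: Hydroperoxide-mediated imide hydrolysis (exocyclic acyl cleavage even for hindered N-acyl oxazolidinones) followed by sulfite reduction of the peracid; the basic medium should leave ketal and silyl ether intact.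

Step 10
Reactants: 17 carboxylic acid
Product: 19 (4aS,5S,8aS)-8a-methoxy-4a-methyl-5-[(3S)-3-methyl-3-(triethylsilyloxy)pent-4-en-1-yl]octahydro-2H-chromen-6-one, via hydroperoxy acid 18 (not isolated)
Conditions: LiN(i-Pr)2 (2.3 equiv), THF, −78 to 0 °C; O2, −78 °C; cold dilute HCl to pH 5; Me2NCH(OMe)2, CH2Cl2, rt
Reagents that add atoms: dioxygen, O=O
Why: Oxygenation of the carboxylic acid dianion (enolate autoxidation) and dehydrative decarboxylation of the α-hydroperoxy acid (oxidative decarboxylation of an acid to a ketone) erase the acyl-bearing centre on purpose; the neighbouring CH, should it epimerise, is biased by the trans-fused ketal towards the required equatorial side chain.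

Step 11
Reactants: 19 ring ketone
Product: 20 (4aS,5S,6R,8aS)-8a-methoxy-4a,6-dimethyl-5-[(3S)-3-methyl-3-(triethylsilyloxy)pent-4-en-1-yl]octahydro-2H-chromen-6-ol
Conditions: MeLi, CeCl3, THF, −78 °C
Reagents that add atoms: methyllithium, [Li]C
Why: Organocerium 1,2-addition to an enolisable ketone; methyl should enter equatorially because the axial face is blocked by the syn-axial angular C-methyl group two carbons away (the 3,3,5-trimethylcyclohexanone situation), giving the axial tertiary alcohol cis to the side chain.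

Step 12
Reactants: 20 tertiary alcohol
Product: 21 triethylsilyl ether of 20 [(4aS,5S,6R,8aS)-8a-methoxy-4a,6-dimethyl-5-[(3S)-3-methyl-3-(triethylsilyloxy)pent-4-en-1-yl]-6-(triethylsilyloxy)octahydro-2H-chromene]
Conditions: KN(SiMe3)2, Et3SiCl, THF, −78 to 0 °C
Reagents that add atoms: chlorotriethylsilane, CC[Si](Cl)(CC)CC
Why: Silyl ether formation through the potassium alkoxide, i.e. under basic conditions that should not touch the acid-labile ketal.

Step 13
Reactants: 21 bis(silyl ether) ketal
Product: 22 (2S,3S,4R)-2-(3-hydroxypropyl)-2,4-dimethyl-3-[(3S)-3-methyl-3-(triethylsilyloxy)pent-4-en-1-yl]-4-(triethylsilyloxy)cyclohexan-1-one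
Conditions: PPTS (cat.), acetone/H2O, 0 °C to rt
Reagents that add atoms: water, O
Why: Ketal hydrolysis through the tertiary oxocarbenium ion opens the temporary ring and releases the ring ketone and the 3-hydroxypropyl arm; the tertiary silyl ethers should survive the brief mild acid.

Step 14
Reactants: 22 hydroxy ketone
Product: 24 (2S,3S,4R)-2,4-dimethyl-2-(4-methylpent-3-en-1-yl)-3-[(3S)-3-methyl-3-(triethylsilyloxy)pent-4-en-1-yl]-4-(triethylsilyloxy)cyclohexan-1-one, via keto aldehyde 23 (not isolated)
Conditions: DMP, pyridine, CH2Cl2, 0 °C to rt; crude 23 added to Ph3P=CMe2 (from i-PrPPh3I, n-BuLi), THF, −78 to 0 °C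
Reagents that add atoms: isopropylidenetriphenylphosphorane (made from isopropyltriphenylphosphonium iodide and n-BuLi), CC(C)=P(c1ccccc1)(c1ccccc1)c1ccccc1
Why: Alcohol oxidation followed by Wittig olefination; the non-stabilised ylide should add to the aldehyde much faster than to the ketone flanked by the quaternary carbon, and not isolating the 1,5-keto aldehyde avoids its aldol cyclisation.

Step 15
Reactants: 24 ring ketone
Product: 25 (1R,2S,3S,4R)-2,4-dimethyl-2-(4-methylpent-3-en-1-yl)-3-[(3S)-3-methyl-3-(triethylsilyloxy)pent-4-en-1-yl]-4-(triethylsilyloxy)cyclohexan-1-ol (hydroxyl axial, trans to the neighbouring C-methyl group)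
Conditions: LiBH(s-Bu)3, THF, −78 °C; aq. NaOH, H2O2
Reagents that add atoms: none
Why: Ketone reduction with a bulky trialkylborohydride; in the chair with equatorial side chain and axial C-methyl group the hydride should arrive equatorially and give the axial alcohol, as known for cyclohexanones flanked by a quaternary carbon such as 4,4-dimethyl-3-keto terpenoids.

Step 16
Reactants: 25 axial alcohol
Product: 26 bis(triethylsilyl) ether of the target [(1R,2S,3S,4S)-4-bromo-1,3-dimethyl-3-(4-methylpent-3-en-1-yl)-2-[(3S)-3-methyl-3-(triethylsilyloxy)pent-4-en-1-yl]-1-(triethylsilyloxy)cyclohexane]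
Conditions: CBr4, PPh3, 2,6-lutidine, toluene, 60 °C
Reagents that add atoms: tetrabromomethane, BrC(Br)(Br)Br
Why: Appel reaction; bromide should displace the alkoxyphosphonium group with inversion (SN2), turning the axial alcohol into the equatorial bromide, as known for neopentylic secondary bromides of bromoterpenoids.

Step 17
Reactants: 26 bromide
Product: 27 (1R,2S,3S,4S)-4-bromo-2-[(3S)-3-hydroxy-3-methylpent-4-en-1-yl]-1,3-dimethyl-3-(4-methylpent-3-en-1-yl)cyclohexan-1-ol (CNP0237376.1)
Conditions: HF·pyridine, pyridine, THF, 0 °C to rt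
Reagents that add atoms: none
Why: Fluoride-mediated desilylation of both tertiary silyl ethers; the buffered reagent should spare the tertiary allylic alcohol and the equatorial bromide, which has no antiperiplanar hydrogen for E2 elimination.

**Compound list**
1 | δ-valerolactone (oxan-2-one) | O=C1CCCCO1 | starting material
2 | 3-methyloxan-2-one (racemic) | CC1CCCOC1=O | intermediate
3 | 5-methyl-3,4-dihydro-2H-pyran-6-yl diphenyl phosphate | CC1=C(OP(=O)(Oc2ccccc2)Oc2ccccc2)OCCC1 | intermediate
4 | 6-ethenyl-5-methyl-3,4-dihydro-2H-pyran | C=CC1=C(C)CCCO1 | intermediate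
5 | (S)-(+)-linalool, (3S)-3,7-dimethylocta-1,6-dien-3-ol | C=C[C@@](C)(O)CCC=C(C)C | starting material
6 | (3S)-3,7-dimethyl-3-(triethylsilyloxy)octa-1,6-diene | C=C[C@@](C)(O[Si](CC)(CC)CC)CCC=C(C)C | intermediate
7 | secondary ozonide, 3,3-dimethyl-5-[(3S)-3-methyl-3-(triethylsilyloxy)pent-4-en-1-yl]-1,2,4-trioxolane (epimers at the ring CH) | C=C[C@@](C)(O[Si](CC)(CC)CC)CCC1OOC(C)(C)O1 | intermediate
8 | (4S)-4-methyl-4-(triethylsilyloxy)hex-5-enal | C=C[C@@](C)(O[Si](CC)(CC)CC)CCC=O | intermediate
9 | 2-[(4S)-4-methyl-4-(triethylsilyloxy)hex-5-en-1-ylidene]propanedioic acid | C=C[C@@](C)(O[Si](CC)(CC)CC)CCC=C(C(=O)O)C(=O)O | intermediate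
10 | (2E,6S)-6-methyl-6-(triethylsilyloxy)octa-2,7-dienoic acid | C=C[C@@](C)(O[Si](CC)(CC)CC)CC/C=C/C(=O)O | intermediate
11 | (4S)-4-benzyl-1,3-oxazolidin-2-one | O=C1N[C@@H](Cc2ccccc2)CO1 | starting material
12 | mixed anhydride of 10 with pivalic acid | C=C[C@@](C)(O[Si](CC)(CC)CC)CC/C=C/C(=O)OC(=O)C(C)(C)C | intermediate
13 | (4S)-4-benzyl-3-[(2E,6S)-6-methyl-6-(triethylsilyloxy)octa-2,7-dienoyl]-1,3-oxazolidin-2-one | C=C[C@@](C)(O[Si](CC)(CC)CC)CC/C=C/C(=O)N1[C@@H](Cc2ccccc2)COC1=O | intermediate
14 | (4S)-4-benzyl-3-{[(4aS,5R,6S)-4a-methyl-5-[(3S)-3-methyl-3-(triethylsilyloxy)pent-4-en-1-yl]-3,4,4a,5,6,7-hexahydro-2H-chromen-6-yl]carbonyl}-1,3-oxazolidin-2-one (4a-methyl cis to the 5-side chain, 6-acyl trans to it) | C=C[C@@](C)(O[Si](CC)(CC)CC)CC[C@H]1[C@]2(C)CCCOC2=CC[C@@H]1C(=O)N3[C@@H](Cc4ccccc4)COC3=O | intermediate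
15 | (4S)-4-benzyl-3-{[(4aS,5R,6S,8aS)-8a-methoxy-4a-methyl-5-[(3S)-3-methyl-3-(triethylsilyloxy)pent-4-en-1-yl]octahydro-2H-chromen-6-yl]carbonyl}-1,3-oxazolidin-2-one (methoxy trans to the 4a-methyl) | C=C[C@@](C)(O[Si](CC)(CC)CC)CC[C@H]1[C@]2(C)CCCO[C@@]2(OC)CC[C@@H]1C(=O)N3[C@@H](Cc4ccccc4)COC3=O | intermediate
16 | (4aS,5R,6S,8aS)-8a-methoxy-4a-methyl-5-[(3S)-3-methyl-3-(triethylsilyloxy)pent-4-en-1-yl]octahydro-2H-chromene-6-carboperoxoic acid | C=C[C@@](C)(O[Si](CC)(CC)CC)CC[C@H]1[C@]2(C)CCCO[C@@]2(OC)CC[C@@H]1C(=O)OO | intermediate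
17 | (4aS,5R,6S,8aS)-8a-methoxy-4a-methyl-5-[(3S)-3-methyl-3-(triethylsilyloxy)pent-4-en-1-yl]octahydro-2H-chromene-6-carboxylic acid | C=C[C@@](C)(O[Si](CC)(CC)CC)CC[C@H]1[C@]2(C)CCCO[C@@]2(OC)CC[C@@H]1C(=O)O | intermediate
18 | (4aS,5S,8aS)-6-hydroperoxy-8a-methoxy-4a-methyl-5-[(3S)-3-methyl-3-(triethylsilyloxy)pent-4-en-1-yl]octahydro-2H-chromene-6-carboxylic acid (epimers at C6) | C=C[C@@](C)(O[Si](CC)(CC)CC)CC[C@H]1[C@]2(C)CCCO[C@@]2(OC)CCC1(OO)C(=O)O | intermediate
19 | (4aS,5S,8aS)-8a-methoxy-4a-methyl-5-[(3S)-3-methyl-3-(triethylsilyloxy)pent-4-en-1-yl]octahydro-2H-chromen-6-one | C=C[C@@](C)(O[Si](CC)(CC)CC)CC[C@H]1[C@]2(C)CCCO[C@@]2(OC)CCC1=O | intermediate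
20 | (4aS,5S,6R,8aS)-8a-methoxy-4a,6-dimethyl-5-[(3S)-3-methyl-3-(triethylsilyloxy)pent-4-en-1-yl]octahydro-2H-chromen-6-ol | C=C[C@@](C)(O[Si](CC)(CC)CC)CC[C@H]1[C@]2(C)CCCO[C@@]2(OC)CC[C@@]1(C)O | intermediate
21 | triethylsilyl ether of 20 | C=C[C@@](C)(O[Si](CC)(CC)CC)CC[C@H]1[C@]2(C)CCCO[C@@]2(OC)CC[C@@]1(C)O[Si](CC)(CC)CC | intermediate
22 | (2S,3S,4R)-2-(3-hydroxypropyl)-2,4-dimethyl-3-[(3S)-3-methyl-3-(triethylsilyloxy)pent-4-en-1-yl]-4-(triethylsilyloxy)cyclohexan-1-one | C=C[C@@](C)(O[Si](CC)(CC)CC)CC[C@H]1[C@](C)(CCCO)C(=O)CC[C@@]1(C)O[Si](CC)(CC)CC | intermediate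
23 | keto aldehyde, 22 with the CH2OH group oxidised to CHO | C=C[C@@](C)(O[Si](CC)(CC)CC)CC[C@H]1[C@](C)(CCC=O)C(=O)CC[C@@]1(C)O[Si](CC)(CC)CC | intermediate
24 | (2S,3S,4R)-2,4-dimethyl-2-(4-methylpent-3-en-1-yl)-3-[(3S)-3-methyl-3-(triethylsilyloxy)pent-4-en-1-yl]-4-(triethylsilyloxy)cyclohexan-1-one | C=C[C@@](C)(O[Si](CC)(CC)CC)CC[C@H]1[C@](C)(CCC=C(C)C)C(=O)CC[C@@]1(C)O[Si](CC)(CC)CC | intermediate
25 | (1R,2S,3S,4R)-2,4-dimethyl-2-(4-methylpent-3-en-1-yl)-3-[(3S)-3-methyl-3-(triethylsilyloxy)pent-4-en-1-yl]-4-(triethylsilyloxy)cyclohexan-1-ol | C=C[C@@](C)(O[Si](CC)(CC)CC)CC[C@H]1[C@](C)(CCC=C(C)C)[C@H](O)CC[C@@]1(C)O[Si](CC)(CC)CC | intermediate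
26 | (1R,2S,3S,4S)-4-bromo-1,3-dimethyl-3-(4-methylpent-3-en-1-yl)-2-[(3S)-3-methyl-3-(triethylsilyloxy)pent-4-en-1-yl]-1-(triethylsilyloxy)cyclohexane | C=C[C@@](C)(O[Si](CC)(CC)CC)CC[C@H]1[C@](C)(CCC=C(C)C)[C@@H](Br)CC[C@@]1(C)O[Si](CC)(CC)CC | intermediate
27 | (1R,2S,3S,4S)-4-bromo-2-[(3S)-3-hydroxy-3-methylpent-4-en-1-yl]-1,3-dimethyl-3-(4-methylpent-3-en-1-yl)cyclohexan-1-ol | C=C[C@@](C)(O)CC[C@H]1[C@](C)(CCC=C(C)C)[C@@H](Br)CC[C@@]1(C)O | target

Total step count: 17 (three steps to diene 4, four steps to imide 13, ten steps from their union).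
Longest linear sequence: 14 steps (5 to 27, steps 4–17).

**Steps most likely to fail**

1. Step 8. The Lewis acid may consume the acid-labile diene or divert the zwitterionic pathway to cyclobutane or dihydropyran products ([2+2] or hetero-Diels–Alder closure). Endo and facial control may also be eroded at the crowded quaternary terminus. The fallback is a thermal, Lewis-acid-free nitroalkene Diels–Alder route that sets out from aldehyde 8 and diene 4 and comes back at ketone 19. Henry addition of nitromethane to 8 (KOtBu cat., THF/t-BuOH) should give nitro alcohol F1, and dehydration (DCC, CuCl cat.) the (E)-nitroalkene F2. Heating F2 with diene 4 (toluene, 80 °C; nitro endo, same relative configuration of side chain and quaternary carbon) should give enol ether F3, and MeOH/PPTS the nitro ketal F4. This route gives up absolute control of the ring: the two ring-enantiomeric series are diastereomers because of the linalool-derived centre and would be separated by chromatography at F4. A Nef reaction (NaOMe, MeOH; then buffered aqueous TiCl3) would then convert F4 into ketone 19.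

2. Step 16. The neopentylic alkoxyphosphonium ion may ionise, with elimination or 1,2-alkyl shift instead of SN2 displacement. The fallback sets out from alcohol 25: formation of the isolable triflate F5 (Tf2O, pyridine, CH2Cl2, −20 °C) and displacement with a soluble bromide source (Bu4NBr, toluene, rt to 40 °C) would return to bromide 26.

3. Step 10. The acid-labile ketal may be cleaved during the buffered work-up of the hydroperoxy acid, or dianion formation at the hindered ring carbon may be incomplete. The fallback sets out from acid 17 and uses a radical instead of an enolate pathway. Photocatalytic decarboxylative hydroxylation of the carboxylate (9-mesityl-10-methylacridinium perchlorate, O2, blue light; then NaBH4) would give secondary alcohol F6 as an epimer mixture, and oxidation (DMP, pyridine, CH2Cl2) would return to ketone 19.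

**Further compounds**
F1 | step 8 | (5S)-5-methyl-1-nitro-5-(triethylsilyloxy)hept-6-en-2-ol (epimers at C2) | C=C[C@@](C)(O[Si](CC)(CC)CC)CCC(O)C[N+](=O)[O-]
F2 | step 8 | (1E,5S)-5-methyl-1-nitro-5-(triethylsilyloxy)hepta-1,6-diene | C=C[C@@](C)(O[Si](CC)(CC)CC)CC/C=C/[N+](=O)[O-]
F3 | step 8 | (4aS,5S,6S)-4a-methyl-5-[(3S)-3-methyl-3-(triethylsilyloxy)pent-4-en-1-yl]-6-nitro-3,4,4a,5,6,7-hexahydro-2H-chromene | C=C[C@@](C)(O[Si](CC)(CC)CC)CC[C@H]1[C@]2(C)CCCOC2=CC[C@@H]1[N+](=O)[O-]
F4 | step 8 | (4aS,5S,6S,8aS)-8a-methoxy-4a-methyl-5-[(3S)-3-methyl-3-(triethylsilyloxy)pent-4-en-1-yl]-6-nitrooctahydro-2H-chromene | C=C[C@@](C)(O[Si](CC)(CC)CC)CC[C@H]1[C@]2(C)CCCO[C@@]2(OC)CC[C@@H]1[N+](=O)[O-]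
F5 | step 16 | trifluoromethanesulfonate of alcohol 25 | C=C[C@@](C)(O[Si](CC)(CC)CC)CC[C@H]1[C@](C)(CCC=C(C)C)[C@H](OS(=O)(=O)C(F)(F)F)CC[C@@]1(C)O[Si](CC)(CC)CC
F6 | step 10 | (4aS,5S,8aS)-8a-methoxy-4a-methyl-5-[(3S)-3-methyl-3-(triethylsilyloxy)pent-4-en-1-yl]octahydro-2H-chromen-6-ol (epimers at C6) | C=C[C@@](C)(O[Si](CC)(CC)CC)CC[C@H]1[C@]2(C)CCCO[C@@]2(OC)CCC1O
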